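**Retrosynthetic overview**
1. Target 8 ⇐ quinone 7 (reduction) ⇐ acylquinone 6: the O1–C8a aryl ether bond is disconnected. The pyranone ring is the only ring made and is closed last, by attack of the side-chain alcohol on the quinone ring.
2. 6 ⇐ acylhydroquinone 5 by oxidation. The free 5,8-dihydroxy pattern comes directly from the quinone, so no protecting groups are needed.
3. 5 ⇐ β-diketone 4 by asymmetric hydrogenation of the aliphatic ketone. This sets C2, and its C–O bond is not broken afterwards.
4. 4 ⇐ 2',5'-dihydroxyacetophenone 1 + hexadecanoyl chloride 2 by C-acylation of the ketone polyanion. The benzene ring is bought.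

Assumption: the SMILES is read as the (R)-enantiomer, (2R)-5,8-dihydroxy-2-pentadecyl-2,3-dihydro-4H-chromen-4-one.

**Step 1**
Reactants: 1 1-(2,5-dihydroxyphenyl)ethan-1-one (2',5'-dihydroxyacetophenone); 2 hexadecanoyl chloride (palmitoyl chloride)
Product: 4 1-(2,5-dihydroxyphenyl)octadecane-1,3-dione, via trilithium phenoxide-enolate 3 (not isolated)
Conditions: LiN(SiMe3)2 (4.2 equiv), THF, −78 to −10 °C, Ar; then 2 (1.0 equiv), −78 °C to rt; 1 M HCl work-up
Reagents that add atoms: none
Why: Claisen-type C-acylation of a ketone polyanion (a one-pot alternative to the Baker–Venkataraman sequence), in which the enolate carbon of trianion 3 is far more nucleophilic than the two lithium phenoxides, so one equivalent of acyl chloride goes to carbon and the fourth equivalent of base holds the product as its enolate; no stereocenter is formed.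

**Step 2**
Reactants: 4 1-(2,5-dihydroxyphenyl)octadecane-1,3-dione
Product: 5 (3R)-1-(2,5-dihydroxyphenyl)-3-hydroxyoctadecan-1-one
Conditions: H2 (50 atm), RuCl2[(R)-BINAP] (1 mol%), EtOH/CH2Cl2 4:1, 40 °C
Reagents that add atoms: none
Why: Noyori asymmetric hydrogenation of a 1-aryl-1,3-diketone, in which Ru is chelated by both carbonyl oxygens and hydride goes only to the aliphatic C3 ketone (the aryl ketone is conjugated and hydrogen-bonded to the ortho OH), with (R)-BINAP giving the (R)-carbinol in the same sense as with β-keto esters, which sets the only stereocenter.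

**Step 3**
Reactants: 5 (3R)-1-(2,5-dihydroxyphenyl)-3-hydroxyoctadecan-1-one
Product: 8 (2R)-5,8-dihydroxy-2-pentadecyl-2,3-dihydro-4H-chromen-4-one, via acylbenzoquinone 6 (not isolated), via chromenetrione 7 (not isolated)
Conditions: Ag2O (3.0 equiv), MgSO4, CH2Cl2 (0.02 M), rt, dark, 2 h; filter through Celite; then sat. aq. Na2S2O4, EtOAc, rt, 10 min
Reagents that add atoms: none
Why: Proposed new method: a dehydrogenative 6-endo oxa-Michael ring closure, to my knowledge not yet described, in which Ag2O oxidises acylhydroquinone 5 to acylquinone 6, whose ring carbon next to the acyl group (β to both the ketone and a quinone carbonyl, the site where acylquinones are known to take thiols, amines and HCl) is attacked by the tethered secondary alcohol through a six-membered transition state, the adduct aromatises to hydroquinone 8, which is more easily oxidised than 5 and is therefore carried on by the excess Ag2O to the single end point 7, and dithionite then returns 8; the C2 stereocenter is retained because its C–O bond is never broken; the closest known reaction types are intermolecular hetero-Michael additions to 2-acyl-1,4-benzoquinones and the SNAr ring closure of β-hydroxy ketone alkoxides onto 2-fluoroaryl ketones to give chroman-4-ones.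

**Compound list**
1 | 1-(2,5-dihydroxyphenyl)ethan-1-one | CC(=O)c1cc(O)ccc1O | starting material
2 | hexadecanoyl chloride | CCCCCCCCCCCCCCCC(=O)Cl | starting material
3 | trilithium 2-(1-oxidoethenyl)benzene-1,4-diolate | [Li+].[Li+].[Li+].C=C([O-])c1cc([O-])ccc1[O-] | intermediate
4 | 1-(2,5-dihydroxyphenyl)octadecane-1,3-dione | CCCCCCCCCCCCCCCC(=O)CC(=O)c1cc(O)ccc1O | intermediate
5 | (3R)-1-(2,5-dihydroxyphenyl)-3-hydroxyoctadecan-1-one | CCCCCCCCCCCCCCC[C@@H](O)CC(=O)c1cc(O)ccc1O | intermediate
6 | 2-[(3R)-3-hydroxyoctadecanoyl]cyclohexa-2,5-diene-1,4-dione | CCCCCCCCCCCCCCC[C@@H](O)CC(=O)C1=CC(=O)C=CC1=O | intermediate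
7 | (2R)-2-pentadecyl-2,3-dihydro-4H-chromene-4,5,8-trione | CCCCCCCCCCCCCCC[C@@H]1CC(=O)C2=C(O1)C(=O)C=CC2=O | intermediate
8 | (2R)-5,8-dihydroxy-2-pentadecyl-2,3-dihydro-4H-chromen-4-one | CCCCCCCCCCCCCCC[C@@H]1CC(=O)c2c(O)ccc(O)c2O1 | target

**Step count**
Total steps: 3. Longest linear sequence: 3 steps (1 → 4 → 5 → 8).

**Steps most likely to fail**

Step 3 (the new ring closure). The neutral alcohol may attack 6 too slowly, so that the acylquinone decays by intermolecular pathways. Quinone 7 may also ring-open by β-elimination on the mildly basic Ag2O surface. The fallback uses known reaction types, sets out from 5 and comes back to the route at 7. Oxidise 5 with Ag2O (1.1 equiv), filter, and add HCl in Et2O at 0 °C. Hydrogen chloride adds to acylquinones at the carbon next to the acyl group and gives (3R)-1-(2-chloro-3,6-dihydroxyphenyl)-3-hydroxyoctadecan-1-one F6. A second Ag2O oxidation gives 2-chloro-3-[(3R)-3-hydroxyoctadecanoyl]cyclohexa-2,5-diene-1,4-dione F7. F7 is a vinylogous acyl chloride, and the tethered alcohol displaces its chloride by addition–elimination (Ag2O takes up the HCl) to give 7. Because this is a substitution and not an addition, no hydroquinone is formed and redox exchange does not arise. Dithionite reduction as in step 3 then gives 8. This fallback does not help if 7 itself is the unstable species.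

Step 2. The free 2-hydroxyaryl diketone may bind Ru as a phenoxide chelate, or may cyclodehydrate to the chromone under the slightly acidic conditions. The fallback sets out from 1 and comes back at 5, and takes the phenols out of the stereo-defining step. Benzylate 1 (BnBr, K2CO3, DMF) to 1-[2,5-bis(benzyloxy)phenyl]ethan-1-one F3. Acylate its lithium enolate (LiN(SiMe3)2, 2.2 equiv) with 2 to give 1-[2,5-bis(benzyloxy)phenyl]octadecane-1,3-dione F4. Hydrogenate this non-phenolic aryl diketone with RuCl2[(R)-BINAP] to (3R)-1-[2,5-bis(benzyloxy)phenyl]-3-hydroxyoctadecan-1-one F5. Remove both benzyl groups (H2, 1 atm, Pd/C, EtOAc) to reach 5.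

Step 1. The phenoxides may be O-acylated, or the excess amide base may convert 2 into its ketene. The fallback sets out from 1 and comes back at 4, and uses O-acylation followed by intramolecular O-to-C acyl transfer (Baker–Venkataraman). Acylate both phenols with 2 (2.2 equiv, K2CO3, acetone) to give 2-acetyl-1,4-phenylene dihexadecanoate F1. Treat with KOtBu in THF so that the ketone enolate takes the ortho ester group, giving 4-hydroxy-3-(3-oxooctadecanoyl)phenyl hexadecanoate F2. Cleave the remaining aryl ester with K2CO3 in MeOH to give 4.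

**Further compounds**
F1 | step 1 | 2-acetyl-1,4-phenylene dihexadecanoate | CC(=O)c1cc(OC(=O)CCCCCCCCCCCCCCC)ccc1OC(=O)CCCCCCCCCCCCCCC
F2 | step 1 | 4-hydroxy-3-(3-oxooctadecanoyl)phenyl hexadecanoate | CCCCCCCCCCCCCCCC(=O)CC(=O)c1cc(OC(=O)CCCCCCCCCCCCCCC)ccc1O
F3 | step 2 | 1-[2,5-bis(benzyloxy)phenyl]ethan-1-one | CC(=O)c1cc(OCc2ccccc2)ccc1OCc1ccccc1
F4 | step 2 | 1-[2,5-bis(benzyloxy)phenyl]octadecane-1,3-dione | CCCCCCCCCCCCCCCC(=O)CC(=O)c1cc(OCc2ccccc2)ccc1OCc1ccccc1
F5 | step 2 | (3R)-1-[2,5-bis(benzyloxy)phenyl]-3-hydroxyoctadecan-1-one | CCCCCCCCCCCCCCC[C@@H](O)CC(=O)c1cc(OCc2ccccc2)ccc1OCc1ccccc1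
F6 | step 3 | (3R)-1-(2-chloro-3,6-dihydroxyphenyl)-3-hydroxyoctadecan-1-one | CCCCCCCCCCCCCCC[C@@H](O)CC(=O)c1c(Cl)c(O)ccc1O
F7 | step 3 | 2-chloro-3-[(3R)-3-hydroxyoctadecanoyl]cyclohexa-2,5-diene-1,4-dione | CCCCCCCCCCCCCCC[C@@H](O)CC(=O)C1=C(Cl)C(=O)C=CC1=O
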